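**Assumption (chemistry):** 1,3-dimethoxyacetone (7) is taken as purchasable, and the C5 epimer of the target (methoxy cis to the angular allyl group) is treated as the product of kinetic protonation, not necessarily the more stable epimer.

## Analysis of the target

The target is a 3,3a,4,5-tetrahydro-1-benzofuran-6(2H)-one. Ring A is the dihydrofuran O1–C2–C3–C3a–C7a and ring B the six-membered ring C3a–C4–C5–C6–C7–C7a, fused through C3a–C7a. Ring B is a vinylogous ester (O1–C7a=C7–C6=O) with methoxy groups on C7 and on the sp3 carbon C5. The four stereocentres are 2R, 3S, 3aR and 5S: the C2 methyl and the C3a allyl group lie on one face of ring A, the 3,4,5-trimethoxyphenyl group on C3 lies on the other face, and the C5 methoxy group is cis to the allyl group across C4. The ring fusion forces the angular allyl group to be pseudo-axial on ring B, so the cis C5 methoxy group is pseudo-axial as well; C5 is alpha to the C6 ketone and is the one centre that can epimerise, probably away from the required arrangement. Sensitive functions are the terminal alkene (no hydrogenation), the vinylogous ester and the C5–H. The difficulty lies in the quaternary C3a, flanked by the contiguous stereocentres C3 and C2 and by the enol ether carbon C7a, and in placing the aryl group on C3 opposite to two cis substituents. The strategy rests on C3a being bonded to both C7a and C3: with C3 as a ketone and C7a as a lactone carbonyl, O1–C2–C3–C3a–C7a is (R)-5-methyltetronic acid, whose doubly activated C3a can carry the allyl group and accept the four-carbon unit C4–C7 of ring B.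

## Retrosynthetic reasoning

**C5–H (16 to 15).** The last bond made is C5–H. Compound 15 is the target with C5 unassigned, and both of its epimers give one enolate. Setting C5 last means no later step can scramble it, and the proton can be brought in on the face away from the pseudo-axial allyl group, which leaves the methoxy group cis to allyl.

**C3–aryl (15 to 12 and 13).** The bond between C3 and the arene is cut, giving the C3 carbinol 12 and the aryl bromide 13. The cut is placed here because the required sense at C3 needs the aryl group, not hydrogen, to enter last: a planar C3 intermediate is open on the face away from the cis methyl and allyl groups. Adding the arene to a C3 carbonyl and then removing oxygen would put hydrogen on that open face and give the wrong epimer. A C3 radical captured by an aryl–nickel species meets the requirement. The hydroxyl of 12 is the radical precursor, because C3 is a neopentyl-type secondary carbon at which substitution to a halide with inversion is not credible.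

**C3–H (12 to 11).** The carbinol is taken back to the C3 ketone of 11. The forward reduction only has to distinguish a saturated ketone from the C6 carbonyl, which is deactivated as part of the vinylogous ester.

**C7–C7a and C3a–C4 (11 to 6 and 8).** Opening the enol ether O1–C7a of 11 by formal hydration gives the cyclohexane-1,3-dione 10. Its C7–C7a bond is a Claisen bond from a ketone enolate to a lactone carbonyl, which leads to the Michael adduct 9. The C3a–C4 bond of 9 is the Michael bond between the tetronic acid 6 and the enone 8. These two bonds are cut because they are the only ring B bonds that use the double activation of C3a and deliver C7a at the right oxidation level with no later redox change. The forward reaction must add through carbon, anti to the C2 methyl, close on the lactone and not on the C3 ketone, and leave C2 untouched.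

**C3a–allyl (6 to 5, then 3 and 4).** The allyl group is removed from C3a by a retro-[3,3] shift to the O-allyl ether 5, which comes from the tetronic acid 3 and allyl alcohol 4. Going through oxygen guarantees a single allyl group on carbon; direct C-allylation of 3 would risk a second allylation.

**C3–C3a (3 to 2 to 1).** The tetronic acid ring is opened at the bond between the enol carbon and C3a (target numbering), a Dieckmann-type bond, giving the O-acetyl lactate 2 and then methyl (R)-lactate 1. The C2 stereocentre of the target is thus bought, and the two carbons of the acetyl group become C3a and C7a.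

**C4 (8 to 7).** The terminal methylene of 8, the future C4, is removed to give the symmetric ketone 7; forward, this is an alpha-methylenation with a one-carbon electrophile.

## Alternatives that were turned down

**Alternative 1: quinone methide plus sulfur ylide, (4+1).** The disconnection cuts C2–C3 and O1–C2 of an aromatic dihydrobenzofuran. Forward, the benzhydrol A2 would give an ortho-quinone methide that takes up a chiral sulfur ylide carrying the C2–methyl unit: carbon attack at C3, then phenoxide displacement at C2, giving the trans dihydrobenzofuran A1.
- For: it is convergent, the intermediates are robust arenes, and the trans C2/C3 pair forms in one step with the aryl group already in place. On the C3–aryl bond it is stronger than the chosen route, which must couple a radical at a congested carbon.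
- Against: the absolute configuration depends on reagent control with an unstabilised ylide. C3a must then be made by dearomatising para-allylation of the phenol freed from A1, with O- against C-allylation and facial selectivity as open questions. The resulting dienone A3 still needs chemoselective conjugate reduction of C4=C5 and the same C5 protonation as here.
- Comparison: step count is similar. The chosen route offers chiral-pool control of C2, a quaternary centre made by enolate chemistry, and no dearomatisation.

**Alternative 2: intramolecular Diels–Alder.** The disconnection cuts C3a–C7a and C4–C5. Forward, a tetra-oxygenated diene tethered through O1–C2–C3 adds to a 1,1-disubstituted alkene and gives the cis-fused silyl enol ether A4.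
- For: both rings, the quaternary C3a and its relation to C2 and C3 arise in one step. On bond economy in the key step it is stronger than the chosen route.
- Against: the dienophile is unactivated and the diene electron-rich, so the cycloaddition is electronically unassisted and needs heat. The diene must be made with defined geometry and is hydrolytically fragile, and the allyl group offers a second alkene. A4 has a C7a–H and the wrong C5 epimer, so a dehydrogenation to C7=C7a and an epimerisation follow.
- Comparison: the chosen route brings C7a in as a carbonyl carbon and needs no oxidation after ring formation.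

**Alternative 3: oxa-Michael desymmetrisation of a cyclohexadienone.** The disconnection cuts O1–C7a. Forward, the C2 alkoxide of the 4,4-disubstituted dienone A6 adds 5-exo to one of the two enone beta-carbons and the enolate is silylated to A5.
- For: the ring closure is easy, and C2 and C3 are set beforehand in an open chain. The aryl group is in place from the start, which is stronger than the late coupling here.
- Against: the two enone arms are diastereotopic and the addition is reversible, so C3a is set by a thermodynamic preference that cannot be predicted with confidence. A6 itself needs a dearomatising para-allylation. A5 has the double bonds on the wrong side, so it must be oxidised to the dienone A3 and then reduced selectively at C4=C5, with C5 protonation again at the end.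
- Comparison: it is longer in redox steps; the chosen route is redox-neutral after the annulation except for one ketone reduction.

Key step: step 6

## Route

**Step 1**
Reactants: 1 methyl (R)-lactate
Product: 2 methyl (2R)-2-(acetyloxy)propanoate
Conditions: Ac2O, pyridine, DMAP (cat.), CH2Cl2, 0 °C to rt
Reagents that add atoms: acetic anhydride, CC(=O)OC(C)=O
Why: DMAP-catalysed O-acylation of a secondary alcohol; no bond to the stereocentre is touched, so the R configuration is carried over.

**Step 2**
Reactants: 2 methyl (2R)-2-(acetyloxy)propanoate
Product: 3 (5R)-4-hydroxy-5-methylfuran-2(5H)-one [(R)-5-methyltetronic acid]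
Conditions: LiN(SiMe3)2 (2.2 equiv), THF, −78 °C; then aq. HCl
Reagents that add atoms: none
Why: Intramolecular Claisen (Dieckmann) condensation: the acetate enolate attacks the neighbouring methyl ester and methoxide leaves; the product is held as its tetronate anion, and at −78 °C the lactate C–H is not removed, so the stereocentre should survive.

**Step 3**
Reactants: 3 (5R)-4-hydroxy-5-methylfuran-2(5H)-one; 4 allyl alcohol
Product: 5 (5R)-4-(allyloxy)-5-methylfuran-2(5H)-one
Conditions: PPh3, diisopropyl azodicarboxylate, THF, 0 °C to rt
Reagents that add atoms: none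
Why: Mitsunobu etherification; the vinylogous acid OH (pKa about 4) is an ideal acidic partner and is alkylated on the 4-oxygen, without C-allylation.

**Step 4**
Reactants: 5 (5R)-4-(allyloxy)-5-methylfuran-2(5H)-one
Product: 6 (5R)-3-allyl-4-hydroxy-5-methylfuran-2(5H)-one
Conditions: PhMe, 150 °C, sealed tube
Reagents that add atoms: none
Why: Claisen [3,3] rearrangement of the allyl vinyl ether to the ring carbon, then tautomerisation to the tetronic acid; exactly one allyl group reaches carbon and the C5 stereocentre is not involved.

**Step 5**
Reactants: 7 1,3-dimethoxyacetone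
Product: 8 1,3-dimethoxybut-3-en-2-one
Conditions: (CH2O)n, i-Pr2NH·CF3CO2H, CF3CO2H (cat.), THF, reflux; 7 in excess
Reagents that add atoms: formaldehyde (as paraformaldehyde), C=O
Why: Mannich-type alpha-methylenation (aminomethylation then elimination of the amine) at one of the two equivalent alpha-methylene groups; excess ketone limits a second methylenation.

**Step 6**
Reactants: 6 (5R)-3-allyl-4-hydroxy-5-methylfuran-2(5H)-one; 8 1,3-dimethoxybut-3-en-2-one
Product: 11 (2R,3aS,5RS)-3a-allyl-5,7-dimethoxy-2-methyl-4,5-dihydro-1-benzofuran-3,6(2H,3aH)-dione, via Michael adduct 9 (not isolated), via ring-opened trione 10 (not isolated)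
Conditions: Et3N (1 equiv), MeCN, rt to 40 °C; evaporate; LiN(SiMe3)2 (1.1 equiv), THF, −78 to 0 °C; AcOH; TsOH·H2O (cat.), PhMe, 40 °C
Reagents that add atoms: none
Why: This is a Michael–Claisen annulation of the kind that turns an ester and an enone into a cyclohexane-1,3-dione, here with a lactone carbonyl as the acyl acceptor. The ammonium tetronate of 6 is a soft ambident anion that adds through C3a to the terminal CH2 of 8 (O-addition is reversible), forming C3a–C4 and giving 9. LiN(SiMe3)2 then removes a proton from the unhindered C7 methylene, and the enolate attacks the lactone carbonyl C7a in a 6-exo-trig closure of ring B; collapse of the tetrahedral intermediate breaks O1–C7a, and the freed alkoxide is quenched by the acidic C7–H of the new 1,3-dione, so 10 forms as its stabilised enolate. That enolate is the thermodynamic sink, whereas the competing aldol on the C3 ketone is reversible and meets a carbonyl hindered on both sides. On acidification the C2 hydroxyl adds to the C7a carbonyl (5-exo-trig) and dehydration gives the vinylogous ester, so ring A is restored on C7a with C3 left as a ketone. C3a is set in the Michael step by the C2 methyl group: the planar tetronate is attacked on the face away from it, which leaves the allyl group cis to methyl (3aS in 11, the arrangement that becomes 3aR in the target). C5 forms alpha to the C6 ketone without control and is carried as a mixture until step 9. The step needs C- over O-alkylation, Claisen at C7a over aldol at C3, and no enolisation at C2; the soft acceptor, kinetic deprotonation of the CH2 at −78 °C with one equivalent of base, and a short, mild acid treatment are meant to secure these.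

**Step 7**
Reactants: 11 (2R,3aS,5RS)-3a-allyl-5,7-dimethoxy-2-methyl-4,5-dihydro-1-benzofuran-3,6(2H,3aH)-dione
Product: 12 (2R,3R,3aR,5RS)-3a-allyl-3-hydroxy-5,7-dimethoxy-2-methyl-3,3a,4,5-tetrahydro-1-benzofuran-6(2H)-one
Conditions: NaBH4, MeOH/CH2Cl2, −78 to −40 °C
Reagents that add atoms: none
Why: Chemoselective 1,2-reduction of the saturated C3 ketone; the C6 carbonyl is deactivated as a vinylogous ester. Hydride should enter anti to the cis methyl and allyl groups (3R carbinol), but this configuration is of no consequence because C3 becomes a radical in step 8.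

**Step 8**
Reactants: 12 (2R,3R,3aR,5RS)-3a-allyl-3-hydroxy-5,7-dimethoxy-2-methyl-3,3a,4,5-tetrahydro-1-benzofuran-6(2H)-one; 13 5-bromo-1,2,3-trimethoxybenzene
Product: 15 (2R,3S,3aR,5RS)-3a-allyl-5,7-dimethoxy-2-methyl-3-(3,4,5-trimethoxyphenyl)-3,3a,4,5-tetrahydro-1-benzofuran-6(2H)-one, via benzoxazoline adduct 14 (not isolated)
Conditions: 5,7-di-tert-butyl-3-phenyl-1,3-benzoxazol-3-ium tetrafluoroborate, pyridine, MTBE, rt; then 13 (1.5 equiv), [Ir(ppy)2(dtbbpy)]PF6 (cat.; ppy = 2-phenylpyridinato, dtbbpy = 4,4'-di-tert-butyl-2,2'-bipyridine), NiBr2(dme) (cat.; dme = 1,2-dimethoxyethane), dtbbpy (cat.), quinuclidine, DMA/MTBE, blue LED, rt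
Reagents that add atoms: 5,7-di-tert-butyl-3-phenyl-1,3-benzoxazol-3-ium tetrafluoroborate, CC(C)(C)c1cc(C(C)(C)C)c2oc[n+](-c3ccccc3)c2c1.F[B-](F)(F)F (its atoms stay in 14 only; 15 takes none)
Why: Deoxygenative C(sp3)–C(sp2) cross-coupling of an alcohol by photoredox/nickel dual catalysis: 12 adds to the azolium carbon to give 14, and oxidation and deprotonation of the aminal give a radical that cleaves the C3–O bond, releasing the secondary C3 radical. The aryl–nickel bromide complex of divalent nickel formed from 13 captures that radical on the face opposite the cis C2 methyl and C3a allyl groups, and reductive elimination gives the 3S centre with aryl trans to both.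

**Step 9**
Reactants: 15 (2R,3S,3aR,5RS)-3a-allyl-5,7-dimethoxy-2-methyl-3-(3,4,5-trimethoxyphenyl)-3,3a,4,5-tetrahydro-1-benzofuran-6(2H)-one
Product: 16 (2R,3S,3aR,5S)-3a-allyl-5,7-dimethoxy-2-methyl-3-(3,4,5-trimethoxyphenyl)-3,3a,4,5-tetrahydro-1-benzofuran-6(2H)-one (target)
Conditions: LiN(i-Pr)2, THF, −78 °C; then 2,6-di-tert-butyl-4-methylphenol, −78 °C; aq. NH4Cl
Reagents that add atoms: none
Why: Kinetic alpha'-deprotonation of the vinylogous ester (C5 is the only enolisable position, since C3a is quaternary) brings both C5 epimers to one enolate. Kinetic protonation by a bulky phenol should occur on the face away from the pseudo-axial allyl group, leaving the methoxy group cis to allyl (5S).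

## Compound list

1 | methyl (R)-lactate | C[C@@H](O)C(=O)OC | starting material
2 | methyl (2R)-2-(acetyloxy)propanoate | C[C@@H](OC(C)=O)C(=O)OC | intermediate
3 | (5R)-4-hydroxy-5-methylfuran-2(5H)-one | C[C@H]1OC(=O)C=C1O | intermediate
4 | allyl alcohol | C=CCO | starting material
5 | (5R)-4-(allyloxy)-5-methylfuran-2(5H)-one | C[C@H]1OC(=O)C=C1OCC=C | intermediate
6 | (5R)-3-allyl-4-hydroxy-5-methylfuran-2(5H)-one | C[C@H]1OC(=O)C(CC=C)=C1O | intermediate
7 | 1,3-dimethoxyacetone | COCC(=O)COC | starting material
8 | 1,3-dimethoxybut-3-en-2-one | C=C(OC)C(=O)COC | intermediate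
9 | (3R,5R)-3-allyl-3-(2,4-dimethoxy-3-oxobutyl)-5-methylfuran-2,4(3H,5H)-dione, side-chain C–OMe centre unassigned | C=CC[C@]1(CC(OC)C(=O)COC)C(=O)O[C@H](C)C1=O | intermediate (not isolated)
10 | (4R)-4-allyl-4-[(2R)-2-hydroxypropanoyl]-2,6-dimethoxycyclohexane-1,3-dione, C2 and C6 unassigned | C=CC[C@]1(C(=O)[C@@H](C)O)CC(OC)C(=O)C(OC)C1=O | intermediate (not isolated)
11 | (2R,3aS,5RS)-3a-allyl-5,7-dimethoxy-2-methyl-4,5-dihydro-1-benzofuran-3,6(2H,3aH)-dione | C=CC[C@]12CC(OC)C(=O)C(OC)=C1O[C@H](C)C2=O | intermediate
12 | (2R,3R,3aR,5RS)-3a-allyl-3-hydroxy-5,7-dimethoxy-2-methyl-3,3a,4,5-tetrahydro-1-benzofuran-6(2H)-one | C=CC[C@]12CC(OC)C(=O)C(OC)=C1O[C@H](C)[C@@H]2O | intermediate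
13 | 5-bromo-1,2,3-trimethoxybenzene | COc1cc(Br)cc(OC)c1OC | starting material
14 | 2-O-(C3 of 12) adduct: 5,7-di-tert-butyl-3-phenyl-2,3-dihydro-1,3-benzoxazol-2-yl ether of 12, aminal carbon unassigned | C=CC[C@]12CC(OC)C(=O)C(OC)=C1O[C@H](C)[C@@H]2OC1Oc2c(C(C)(C)C)cc(C(C)(C)C)cc2N1c1ccccc1 | intermediate (not isolated)
15 | (2R,3S,3aR,5RS)-3a-allyl-5,7-dimethoxy-2-methyl-3-(3,4,5-trimethoxyphenyl)-3,3a,4,5-tetrahydro-1-benzofuran-6(2H)-one | C=CC[C@]12CC(OC)C(=O)C(OC)=C1O[C@H](C)[C@H]2c1cc(OC)c(OC)c(OC)c1 | intermediate
16 | (2R,3S,3aR,5S)-3a-allyl-5,7-dimethoxy-2-methyl-3-(3,4,5-trimethoxyphenyl)-3,3a,4,5-tetrahydro-1-benzofuran-6(2H)-one | C=CC[C@]12C[C@H](OC)C(=O)C(OC)=C1O[C@H](C)[C@H]2c1cc(OC)c(OC)c(OC)c1 | target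

## Step count and least certain steps

Total steps: 9. Longest linear sequence: 8 steps (steps 1–4 and 6–9, from 1); step 5 supplies the second fragment.

**Step 6 (key step).**
- Most likely failures: sluggish or reversible Michael addition, because 8 is a captodative, weakly electrophilic enone and the tetronate a highly stabilised donor; ring closure by aldol on the C3 ketone in place of acylation at C7a; base-induced enolisation at C2 of 9, which erodes both diastereomeric and enantiomeric purity; and only moderate facial bias from a single methyl group two atoms away from C3a.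
- Fallback: leave the tetronic acid oxidation level.
  - Setting out from 3, hydrogenation (H2, Rh/Al2O3, EtOAc), which adds anti to the methyl group, should give (4R,5R)-4-hydroxy-5-methyldihydrofuran-2(3H)-one F1.
  - 4-Methoxybenzyl trichloroacetimidate with catalytic acid gives (4R,5R)-4-[(4-methoxybenzyl)oxy]-5-methyldihydrofuran-2(3H)-one F2.
  - LiN(i-Pr)2 and allyl bromide give (3R,4R,5R)-3-allyl-4-[(4-methoxybenzyl)oxy]-5-methyldihydrofuran-2(3H)-one F3.
  - A second deprotonation gives a lithium enolate, far more nucleophilic than a tetronate, that adds to 8 on the face anti to the adjacent ether and the methyl group. This gives the Michael adduct (4R,5R)-3-allyl-3-(2,4-dimethoxy-3-oxobutyl)-4-[(4-methoxybenzyl)oxy]-5-methyldihydrofuran-2(3H)-one F4, with allyl cis to both.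
  - With C3 as an ether, no ketone competes with the lactone carbonyl and no acidic C2–H is present. Claisen closure with KOt-Bu followed by TsOH gives (2R,3R,3aR,5RS)-3a-allyl-5,7-dimethoxy-3-[(4-methoxybenzyl)oxy]-2-methyl-3,3a,4,5-tetrahydro-1-benzofuran-6(2H)-one F5.
  - DDQ removes the benzyl ether and the route is rejoined at 12.

**Step 8.**
- Most likely failures: slow condensation of the hindered neopentyl-type alcohol with the azolium salt; slow capture of the congested C3 radical by nickel, leading to simple reduction at C3 or to beta-scission of the C2–O1 bond with opening of ring A; side reactions at the terminal alkene; and incomplete facial selectivity, since the open face is shielded only relative to two substituents.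
- Fallback: change the radical precursor and the way the radical is made. From 12, oxalyl chloride and then aqueous CsHCO3 give the cesium oxalate of 12 F6. Single-electron oxidation with loss of two molecules of CO2 ([Ir(dF(CF3)ppy)2(dtbbpy)]PF6, NiBr2(dme), dtbbpy, 13, dioxane/DMSO, blue light, 70 °C) generates the same C3 radical by a decarboxylative path and returns to the route at 15.

**Step 9.**
- Most likely failures: protonation of the lithium enolate on oxygen followed by unselective ketonisation of the enol, and equilibration during work-up toward the presumably more stable epimer with methoxy trans to allyl.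
- Fallback: from 15, trap the enolate (LiN(i-Pr)2, Me3SiCl) as the trimethylsilyl dienol ether F7 and protonate this neutral ether with CF3CO2H in CH2Cl2 at −78 °C. With oxygen blocked, the proton must go to C5 directly, again from the face away from the allyl group, and desilylation gives 16.

**Step 5.**
- Most likely failures: methylenation on both sides of the symmetric ketone and oligomerisation of the electron-rich enone on heating.
- Fallback: a regiospecific stepwise sequence from 7. Me3SiOTf and Et3N give 1,3-dimethoxy-2-(trimethylsilyloxy)prop-1-ene F8; dimethyl(methylene)ammonium iodide gives the Mannich base 4-(dimethylamino)-1,3-dimethoxybutan-2-one F9; MeI gives (2,4-dimethoxy-3-oxobutyl)trimethylammonium iodide F10; NaHCO3 then eliminates the amine to give 8.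

## Further compounds

F1 | step 6 | (4R,5R)-4-hydroxy-5-methyldihydrofuran-2(3H)-one | C[C@H]1OC(=O)C[C@H]1O
F2 | step 6 | (4R,5R)-4-[(4-methoxybenzyl)oxy]-5-methyldihydrofuran-2(3H)-one | C[C@H]1OC(=O)C[C@H]1OCc1ccc(OC)cc1
F3 | step 6 | (3R,4R,5R)-3-allyl-4-[(4-methoxybenzyl)oxy]-5-methyldihydrofuran-2(3H)-one | C[C@H]1OC(=O)[C@H](CC=C)[C@H]1OCc1ccc(OC)cc1
F4 | step 6 | (4R,5R)-3-allyl-3-(2,4-dimethoxy-3-oxobutyl)-4-[(4-methoxybenzyl)oxy]-5-methyldihydrofuran-2(3H)-one, allyl cis to ether and methyl | C[C@H]1OC(=O)[C@](CC=C)(CC(OC)C(=O)COC)[C@H]1OCc1ccc(OC)cc1
F5 | step 6 | (2R,3R,3aR,5RS)-3a-allyl-5,7-dimethoxy-3-[(4-methoxybenzyl)oxy]-2-methyl-3,3a,4,5-tetrahydro-1-benzofuran-6(2H)-one | C=CC[C@]12CC(OC)C(=O)C(OC)=C1O[C@H](C)[C@@H]2OCc1ccc(OC)cc1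
F6 | step 8 | cesium oxalate (C3 half-ester) of 12 | C=CC[C@]12CC(OC)C(=O)C(OC)=C1O[C@H](C)[C@@H]2OC(=O)C(=O)[O-].[Cs+]
F7 | step 9 | (2R,3S,3aR)-3a-allyl-5,7-dimethoxy-2-methyl-3-(3,4,5-trimethoxyphenyl)-6-(trimethylsilyloxy)-2,3,3a,4-tetrahydro-1-benzofuran | C=CC[C@]12CC(OC)=C(O[Si](C)(C)C)C(OC)=C1O[C@H](C)[C@H]2c1cc(OC)c(OC)c(OC)c1
F8 | step 5 | 1,3-dimethoxy-2-(trimethylsilyloxy)prop-1-ene | COC=C(COC)O[Si](C)(C)C
F9 | step 5 | 4-(dimethylamino)-1,3-dimethoxybutan-2-one | COCC(=O)C(OC)CN(C)C
F10 | step 5 | (2,4-dimethoxy-3-oxobutyl)trimethylammonium iodide | COCC(=O)C(OC)C[N+](C)(C)C.[I-]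
A1 | alternative 1 | (2R,3S)-6-(benzyloxy)-5,7-dimethoxy-2-methyl-3-(3,4,5-trimethoxyphenyl)-2,3-dihydro-1-benzofuran | COc1c(OCc2ccccc2)c(OC)cc2c1O[C@H](C)[C@H]2c1cc(OC)c(OC)c(OC)c1
A2 | alternative 1 | [4-(benzyloxy)-2-hydroxy-3,5-dimethoxyphenyl](3,4,5-trimethoxyphenyl)methanol | COc1cc(C(O)c2cc(OC)c(OC)c(OC)c2)c(O)c(OC)c1OCc1ccccc1
A3 | alternative 1 | (2R,3S,3aS)-3a-allyl-5,7-dimethoxy-2-methyl-3-(3,4,5-trimethoxyphenyl)-2,3-dihydro-1-benzofuran-6(3aH)-one | C=CC[C@]12C=C(OC)C(=O)C(OC)=C1O[C@H](C)[C@H]2c1cc(OC)c(OC)c(OC)c1
A4 | alternative 2 | (2R,3S,3aR,5R,7aS)-3a-allyl-6-[(tert-butyldimethylsilyl)oxy]-5,7-dimethoxy-2-methyl-3-(3,4,5-trimethoxyphenyl)-2,3,3a,4,5,7a-hexahydro-1-benzofuran | C=CC[C@]12C[C@@H](OC)C(O[Si](C)(C)C(C)(C)C)=C(OC)[C@H]1O[C@H](C)[C@H]2c1cc(OC)c(OC)c(OC)c1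
A5 | alternative 3 | (2R,3S,3aS,7aS)-3a-allyl-5,7-dimethoxy-2-methyl-3-(3,4,5-trimethoxyphenyl)-6-(trimethylsilyloxy)-2,3,3a,7a-tetrahydro-1-benzofuran | C=CC[C@]12C=C(OC)C(O[Si](C)(C)C)=C(OC)[C@H]1O[C@H](C)[C@H]2c1cc(OC)c(OC)c(OC)c1
A6 | alternative 3 | 4-allyl-4-[(1S,2R)-2-hydroxy-1-(3,4,5-trimethoxyphenyl)propyl]-2,6-dimethoxycyclohexa-2,5-dien-1-one | C=CCC1(C=C(OC)C(=O)C(OC)=C1)[C@@H]([C@@H](C)O)c1cc(OC)c(OC)c(OC)c1
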